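**Retrosynthetic overview**
1. Target 37 ⇐ dihydroxylation of the strained E-C3=C4 olefin (last step) ⇐ angeloylation of C8–OH ⇐ C8–OH-directed epoxidation of the Z-C1=C10 olefin of hydroxy dienolide 32.
2. 32 ⇐ reagent-controlled reduction of keto lactone 31 ⇐ PMB removal and lactonisation of keto acrylate 29 (γ-lactone ring).
3. Key step: 29 ⇐ anionic oxy-Cope ring expansion (six to ten) of cyclohexenol 24, the enolate being trapped in the same flask with methyl 3-nitroacrylate; this sets C6, C7 and the 3E olefin and carries the ring olefin over as 1(10)Z.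
4. 24 ⇐ ketone 14 + PMB-oxyacetylide, then trans-hydroalumination to the (E)-enol ether.
5. 14 ⇐ ring-closing metathesis of dienone 13 ⇐ Evans deconjugative allylation (only source of absolute configuration). Ring order: cyclohexene, ten-membered carbocycle, lactone, oxirane.

Assumption: germacrane numbering is used for the ten-membered ring (C6 lactone carbinol, C7 ring fusion, C8 ester carbon, C1/C10 epoxide, C3/C4 diol), which makes the target (1R,3S,4S,6R,7S,8R,10S), and methyl (E)-3-nitroacrylate is taken as purchasable.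

**Route**

Step 1
Reactants: 1 (4R)-4-benzyl-1,3-oxazolidin-2-one; 2 3-methylbut-2-enoyl chloride
Product: 4 (4R)-4-benzyl-3-(3-methylbut-2-enoyl)-1,3-oxazolidin-2-one, via lithium oxazolidinide 3 (not isolated)
Conditions: n-BuLi, THF, −78 °C; then 2, −78 to 0 °C
Reagents that add atoms: none
Why: N-acylation of the lithiated Evans auxiliary by the acid chloride (nucleophilic acyl substitution), no stereocenter being formed.

Step 2
Reactants: 4; 5 allyl iodide
Product: 7 (4R)-4-benzyl-3-[(2R)-2-(prop-1-en-2-yl)pent-4-enoyl]-1,3-oxazolidin-2-one, via sodium dienolate 6 (not isolated)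
Conditions: NaN(SiMe3)2, THF, −78 °C; then allyl iodide, −78 to −40 °C
Reagents that add atoms: none
Why: γ-deprotonation gives the chelated Z(O)-dienolate, which is allylated at the α-carbon on the face away from the benzyl group (Evans auxiliary-controlled deconjugative alkylation), setting the future C3 centre as R.

Step 3
Reactants: 7; 8 N,O-dimethylhydroxylamine hydrochloride
Product: 10 (2R)-N-methoxy-N-methyl-2-(prop-1-en-2-yl)pent-4-enamide, via aluminium amide 9 (not isolated)
Conditions: AlMe3, CH2Cl2, 0 °C; then 7, −10 to 0 °C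
Reagents that add atoms: none
Why: aluminium amide transamidation (Weinreb aminolysis) opens the exocyclic imide carbonyl under non-basic conditions, so the α-stereocenter is kept and auxiliary 1 is returned.

Step 4
Reactants: 10; 11 (2-methylallyl)magnesium chloride
Product: 13 (5R)-2-methyl-5-(prop-1-en-2-yl)octa-1,7-dien-4-one, via chloromagnesium hemiaminal 12 (not isolated)
Conditions: THF, −78 to −20 °C; cold aq NH4Cl
Reagents that add atoms: none
Why: Weinreb ketone synthesis, in which the stable magnesium chelate stops over-addition and releases the epimerisable β,γ-unsaturated ketone only on cold work-up.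

Step 5
Reactants: 13
Product: 14 (2R)-5-methyl-2-(prop-1-en-2-yl)cyclohex-4-en-1-one
Conditions: second-generation Grubbs catalyst RuCl2(=CHPh)(H2IMes)(PCy3) (2 mol %), 1,4-benzoquinone (10 mol %), CH2Cl2, 40 °C
Reagents that add atoms: none
Why: ring-closing metathesis of the allyl and 2-methylallyl arms closes the cyclohexene, whose double bond is cis by necessity and later becomes the 1(10)Z olefin, while the isopropenyl group can only give strained rings and stays.

Step 6
Reactants: 15 (4-methoxyphenyl)methanol; 16 trichloroethene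
Product: 19 1-{[(E)-1,2-dichloroethenyl]oxymethyl}-4-methoxybenzene, via potassium 4-methoxybenzyl oxide 17 (not isolated), via dichloroacetylene 18 (not isolated)
Conditions: KH, THF, 0 °C to rt; then trichloroethene, rt
Reagents that add atoms: none
Why: base-induced dehydrochlorination of trichloroethene followed by anti addition of the alkoxide to the dichloroacetylene formed (nucleophilic addition to a haloalkyne) gives the (E)-dichlorovinyl ether, a stable precursor of the alkoxyacetylide.

Step 7
Reactants: 19; 14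
Product: 22 (1R,2R)-1-{[(4-methoxybenzyl)oxy]ethynyl}-5-methyl-2-(prop-1-en-2-yl)cyclohex-4-en-1-ol, via lithium alkoxyacetylide 20 (not isolated), via dichlorocerium alkoxyacetylide 21 (not isolated)
Conditions: n-BuLi (2.2 equiv), THF, −78 to −40 °C; CeCl3, −78 °C; then 14, −78 °C; aq NaHCO3
Reagents that add atoms: none
Why: elimination and chlorine–lithium exchange give the acetylide, whose weakly basic cerium derivative adds 1,2 to the enolisable ketone from the equatorial direction anti to the neighbouring isopropenyl group (organocerium carbonyl addition), giving the axial tertiary alcohol with the two unsaturated arms trans.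

Step 8
Reactants: 22
Product: 24 (1R,2R)-1-{(E)-2-[(4-methoxybenzyl)oxy]ethenyl}-5-methyl-2-(prop-1-en-2-yl)cyclohex-4-en-1-ol, via cyclic vinylalanate 23 (not isolated)
Conditions: LiAlH4, THF, 0 °C to rt; Na2SO4·10H2O
Reagents that add atoms: none
Why: alkoxide-directed trans-hydroalumination of the propargylic alcohol followed by protonolysis with retention gives the (E)-enol ether only, which the basic work-up protects from acid-catalysed rearrangement.

Step 9
Reactants: 24; 25 methyl (E)-3-nitroprop-2-enoate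
Product: 29 methyl 2-[(1S,2R,4E,7Z)-2-[(4-methoxybenzyl)oxy]-4,8-dimethyl-10-oxocyclodeca-4,7-dien-1-yl]prop-2-enoate, via potassium alkoxide 26 (not isolated), via potassium enolate 27 (not isolated), via nitro ester 28 (not isolated)
Conditions: KN(SiMe3)2, 18-crown-6, THF, 0 to 25 °C; then 25, −78 °C; AcOH; Et3N, 0 °C
Reagents that add atoms: none
Why: anionic oxy-Cope rearrangement through a chair transition state with both alkenyl groups equatorial transfers the chirality of C3/C8 to C6 (R, alkoxy group equatorial because the enol ether is E), creates the 3E olefin and leaves the former ring olefin as 1(10)Z, after which the ten-membered enolate is trapped on its outer face by Michael addition to the nitroacrylate at the carbon next to the ester (C7 S, trans to the C6 oxygen) and E1cB loss of nitrous acid unveils the acrylate.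

Step 10
Reactants: 29
Product: 31 (6R,7S)-8-oxogermacra-1(10)Z,3E,11(13)-trien-12,6-olide, via hydroxy ester 30 (not isolated)
Conditions: DDQ, CH2Cl2/aq NaH2PO4–Na2HPO4 (pH 7), 0 °C; then PPTS (cat.), CH2Cl2, rt
Reagents that add atoms: none
Why: oxidative cleavage of the PMB ether followed by acid-catalysed lactonisation of the γ-hydroxy acrylate closes the trans-fused α-methylene-γ-butyrolactone on the only free hydroxyl, with C6 and C7 untouched.

Step 11
Reactants: 31
Product: 32 (6R,7R,8R)-8-hydroxygermacra-1(10)Z,3E,11(13)-trien-12,6-olide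
Conditions: (S)-2-methyl-CBS-oxazaborolidine (1 equiv), catecholborane, toluene, −78 °C
Reagents that add atoms: none
Why: Corey–Bakshi–Shibata reduction, in which the (S)-oxazaborolidine treats the branched C7 arm as the large group and delivers hydride to give the 8R alcohol (reagent control), while catecholborane leaves the alkenes and the methylene lactone alone.

Step 12
Reactants: 32
Product: 33 (1R,6R,7R,8R,10S)-1,10-epoxy-8-hydroxygermacra-3E,11(13)-dien-12,6-olide
Conditions: VO(acac)2 (5 mol %), t-BuOOH, CH2Cl2, 0 °C to rt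
Reagents that add atoms: tert-butyl hydroperoxide CC(C)(C)OO
Why: vanadium-catalysed hydroxyl-directed epoxidation, in which the homoallylic C8 hydroxyl binds the metal peroxide and delivers oxygen to its own face of the Z-C1=C10 olefin to give the cis (1R,10S) epoxide, while the undirected C3=C4 olefin and the electron-poor methylene lactone do not react.

Step 13
Reactants: 33; 34 angelic acid ((Z)-2-methylbut-2-enoic acid)
Product: 36 (1R,6R,7S,8R,10S)-8-angeloyloxy-1,10-epoxygermacra-3E,11(13)-dien-12,6-olide, via mixed anhydride 35 (not isolated)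
Conditions: 2,4,6-trichlorobenzoyl chloride, Et3N, toluene, rt; then 33, 75 °C
Reagents that add atoms: none
Why: Yamaguchi mixed-anhydride esterification run without a nucleophilic catalyst acylates the hindered C8 hydroxyl and keeps the Z geometry of the angelate, with no stereocenter changed.

Step 14
Reactants: 36
Product: 37 (1R,3S,4S,6R,7S,8R,10S)-8-angeloyloxy-1,10-epoxy-3,4-dihydroxygermacr-11(13)-en-12,6-olide
Conditions: OsO4 (5 mol %), (DHQ)2PHAL (10 mol %), NMO, acetone/H2O, 0 °C
Reagents that add atoms: osmium tetroxide O=[Os](=O)(=O)=O; N-methylmorpholine N-oxide C[N+]1([O-])CCOCC1; water O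
Why: ligand-accelerated osmium tetroxide syn-dihydroxylation picks the strained electron-rich E-C3=C4 olefin over the two acrylate-type alkenes, and the dihydroquinine ligand directs attack to the α face of this trisubstituted E-olefin, which is also the outer face the ring exposes, giving the 3S,4S diol.

**Compound list**
1 | (4R)-4-benzyl-1,3-oxazolidin-2-one | O=C1N[C@H](Cc2ccccc2)CO1 | starting material
2 | 3-methylbut-2-enoyl chloride | CC(C)=CC(Cl)=O | starting material
3 | lithium (4R)-4-benzyl-2-oxo-1,3-oxazolidin-3-ide (formed in the flask) | [Li+].O=C1[N-][C@H](Cc2ccccc2)CO1 | intermediate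
4 | (4R)-4-benzyl-3-(3-methylbut-2-enoyl)-1,3-oxazolidin-2-one | CC(C)=CC(=O)N1[C@H](Cc2ccccc2)COC1=O | intermediate
5 | allyl iodide (3-iodoprop-1-ene) | C=CCI | starting material
6 | sodium (1Z)-1-[(4R)-4-benzyl-2-oxo-1,3-oxazolidin-3-yl]-3-methylbuta-1,3-dien-1-olate (formed in the flask) | [Na+].C=C(C)/C=C(\[O-])N1[C@H](Cc2ccccc2)COC1=O | intermediate
7 | (4R)-4-benzyl-3-[(2R)-2-(prop-1-en-2-yl)pent-4-enoyl]-1,3-oxazolidin-2-one | C=C(C)[C@@H](CC=C)C(=O)N1[C@H](Cc2ccccc2)COC1=O | intermediate
8 | N,O-dimethylhydroxylamine hydrochloride | CNOC.Cl | starting material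
9 | chloro(methyl)aluminium N-methoxy-N-methylamide (formed in the flask) | CON(C)[Al](C)Cl | intermediate
10 | (2R)-N-methoxy-N-methyl-2-(prop-1-en-2-yl)pent-4-enamide | C=C(C)[C@@H](CC=C)C(=O)N(C)OC | intermediate
11 | (2-methylallyl)magnesium chloride | CC(=C)C[Mg]Cl | starting material
12 | chloromagnesium alkoxide of the tetrahedral adduct of 10 and 11 (formed in the flask; new carbinol centre undefined) | C=C(C)[C@@H](CC=C)C(CC(C)=C)(O[Mg]Cl)N(C)OC | intermediate
13 | (5R)-2-methyl-5-(prop-1-en-2-yl)octa-1,7-dien-4-one | C=C(C)[C@@H](CC=C)C(=O)CC(C)=C | intermediate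
14 | (2R)-5-methyl-2-(prop-1-en-2-yl)cyclohex-4-en-1-one | C=C(C)[C@H]1CC=C(C)CC1=O | intermediate
15 | (4-methoxyphenyl)methanol | COc1ccc(CO)cc1 | starting material
16 | trichloroethene | ClC=C(Cl)Cl | starting material
17 | potassium (4-methoxyphenyl)methanolate (formed in the flask) | [K+].COc1ccc(C[O-])cc1 | intermediate
18 | dichloroethyne (formed in the flask) | ClC#CCl | intermediate
19 | 1-{[(E)-1,2-dichloroethenyl]oxymethyl}-4-methoxybenzene | COc1ccc(CO/C(Cl)=C\Cl)cc1 | intermediate
20 | lithium [(4-methoxybenzyl)oxy]acetylide (formed in the flask) | [Li]C#COCc1ccc(OC)cc1 | intermediate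
21 | dichloro{[(4-methoxybenzyl)oxy]ethynyl}cerium (formed in the flask) | Cl[Ce](Cl)C#COCc1ccc(OC)cc1 | intermediate
22 | (1R,2R)-1-{[(4-methoxybenzyl)oxy]ethynyl}-5-methyl-2-(prop-1-en-2-yl)cyclohex-4-en-1-ol | C=C(C)[C@H]1CC=C(C)C[C@]1(O)C#COCc1ccc(OC)cc1 | intermediate
23 | lithium dihydridoaluminate chelate of 22 in which Al bridges the carbinol oxygen and the alkoxy-bearing vinyl carbon (five-membered ring, formed in the flask) | [Li+].C=C(C)[C@H]1CC=C(C)C[C@@]12O[AlH2-]C(OCc3ccc(OC)cc3)=C2 | intermediate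
24 | (1R,2R)-1-{(E)-2-[(4-methoxybenzyl)oxy]ethenyl}-5-methyl-2-(prop-1-en-2-yl)cyclohex-4-en-1-ol | C=C(C)[C@H]1CC=C(C)C[C@]1(O)/C=C/OCc1ccc(OC)cc1 | intermediate
25 | methyl (E)-3-nitroprop-2-enoate | COC(=O)/C=C/[N+](=O)[O-] | starting material
26 | potassium (1R,2R)-1-{(E)-2-[(4-methoxybenzyl)oxy]ethenyl}-5-methyl-2-(prop-1-en-2-yl)cyclohex-4-en-1-olate (formed in the flask) | [K+].C=C(C)[C@H]1CC=C(C)C[C@]1([O-])/C=C/OCc1ccc(OC)cc1 | intermediate
27 | potassium (1Z,3R,5E,8Z)-3-[(4-methoxybenzyl)oxy]-5,9-dimethylcyclodeca-1,5,8-trien-1-olate (formed in the flask) | [K+].[O-]/C1=C\[C@H](OCc2ccc(OC)cc2)C/C(C)=C/C/C=C(C)\C1 | intermediate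
28 | methyl 2-[(1S,2R,4E,7Z)-2-[(4-methoxybenzyl)oxy]-4,8-dimethyl-10-oxocyclodeca-4,7-dien-1-yl]-3-nitropropanoate (both epimers at the propanoate carbon, formed in the flask) | COC(=O)C(C[N+](=O)[O-])[C@@H]1C(=O)C/C(C)=C\C/C=C(C)/C[C@H]1OCc1ccc(OC)cc1 | intermediate
29 | methyl 2-[(1S,2R,4E,7Z)-2-[(4-methoxybenzyl)oxy]-4,8-dimethyl-10-oxocyclodeca-4,7-dien-1-yl]prop-2-enoate | COC(=O)C(=C)[C@@H]1C(=O)C/C(C)=C\C/C=C(C)/C[C@H]1OCc1ccc(OC)cc1 | intermediate
30 | methyl 2-[(1S,2R,4E,7Z)-2-hydroxy-4,8-dimethyl-10-oxocyclodeca-4,7-dien-1-yl]prop-2-enoate (formed in the flask) | COC(=O)C(=C)[C@@H]1C(=O)C/C(C)=C\C/C=C(C)/C[C@H]1O | intermediate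
31 | (6R,7S)-8-oxogermacra-1(10)Z,3E,11(13)-trien-12,6-olide | C=C1C(=O)O[C@@H]2C/C(C)=C/C/C=C(C)\CC(=O)[C@@H]12 | intermediate
32 | (6R,7R,8R)-8-hydroxygermacra-1(10)Z,3E,11(13)-trien-12,6-olide | C=C1C(=O)O[C@@H]2C/C(C)=C/C/C=C(C)\C[C@@H](O)[C@@H]12 | intermediate
33 | (1R,6R,7R,8R,10S)-1,10-epoxy-8-hydroxygermacra-3E,11(13)-dien-12,6-olide | C=C1C(=O)O[C@@H]2C/C(C)=C/C[C@H]3O[C@@]3(C)C[C@@H](O)[C@@H]12 | intermediate
34 | angelic acid, (Z)-2-methylbut-2-enoic acid | C/C=C(/C)C(=O)O | starting material
35 | (Z)-2-methylbut-2-enoic 2,4,6-trichlorobenzoic anhydride (formed in the flask) | C/C=C(/C)C(=O)OC(=O)c1c(Cl)cc(Cl)cc1Cl | intermediate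
36 | (1R,6R,7S,8R,10S)-8-angeloyloxy-1,10-epoxygermacra-3E,11(13)-dien-12,6-olide | C=C1C(=O)O[C@@H]2C/C(C)=C/C[C@H]3O[C@@]3(C)C[C@@H](OC(=O)/C(C)=C\C)[C@@H]12 | intermediate
37 | (1R,3S,4S,6R,7S,8R,10S)-8-angeloyloxy-1,10-epoxy-3,4-dihydroxygermacr-11(13)-en-12,6-olide (CNP0113954.1) | C=C1C(=O)O[C@@H]2C[C@](C)(O)[C@@H](O)C[C@H]3O[C@@]3(C)C[C@@H](OC(=O)/C(C)=C\C)[C@@H]12 | target

**Totals**
Total step count: 14 (13 on the main line plus step 6, which makes side reagent 19).
Longest linear sequence: 13 steps (steps 1–5 and 7–14, from 1 and 2 to 37).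

**Three steps most likely to fail**

Step 9. The β-alkoxy enolate 27 may expel 4-methoxybenzyl oxide (E1cB) before it is trapped, or the bare potassium enolate may give a poor Michael addition. The fallback replaces the oxygen on the vinyl group by silicon, which cannot leave. It sets out from 14: ethynylmagnesium bromide with CeCl3 gives the ethynyl carbinol F3. Hydrosilylation with benzyldimethylsilane (Pt2(dvs)3, dvs = 1,3-divinyltetramethyldisiloxane, P(t-Bu)3) gives the (E)-vinylsilane F4. The same KN(SiMe3)2/18-crown-6 rearrangement with nitroacrylate trapping and Et3N elimination gives the silyl keto acrylate F5. Tamao oxidation (Bu4NF, then H2O2, KHCO3) replaces silicon by hydroxyl with retention at C6 and gives hydroxy ester 30, which lactonises under PPTS, so the fallback returns to the route at 31.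

Step 7. The small linear acetylide may prefer axial attack and give mainly the cis isomer, which would not rearrange through the required chair. The fallback uses an alkenyl metal, for which equatorial attack anti to a 2-alkenyl group is the usual outcome, and forms the C–O bond afterwards. It sets out from 14: (E)-2-(tributylstannyl)vinyllithium (from (E)-Bu3SnCH=CHSnBu3 and n-BuLi) with CeCl3 gives the stannyl dienol F1. Iododestannylation (I2, CH2Cl2, 0 °C) gives the (E)-iodovinyl carbinol F2 with retention. Coupling with alcohol 15 (CuI, 3,4,7,8-tetramethyl-1,10-phenanthroline, Cs2CO3, toluene, 80 °C) forms the enol ether with retention, and the fallback returns to the route at 24.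

Step 11. The ring may override the catalyst and give mainly the 8S alcohol. The fallback accepts what the ring prefers and inverts the carbinol. It sets out from 31: NaBH4 with CeCl3·7H2O (MeOH, −78 °C) gives the 8-epi alcohol F6. A Mitsunobu reaction with formic acid (PPh3, DIAD, THF, 0 °C) gives the inverted 8R formate F7. Brief hydrolysis (NaHCO3, THF/H2O, 0 °C) frees the hydroxyl, and the fallback returns to the route at 32.

**Further compounds**
F1 | step 7 | (1R,2R)-5-methyl-2-(prop-1-en-2-yl)-1-[(E)-2-(tributylstannyl)ethenyl]cyclohex-4-en-1-ol | C=C(C)[C@H]1CC=C(C)C[C@]1(O)/C=C/[Sn](CCCC)(CCCC)CCCC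
F2 | step 7 | (1R,2R)-1-[(E)-2-iodoethenyl]-5-methyl-2-(prop-1-en-2-yl)cyclohex-4-en-1-ol | C=C(C)[C@H]1CC=C(C)C[C@]1(O)/C=C/I
F3 | step 9 | (1R,2R)-1-ethynyl-5-methyl-2-(prop-1-en-2-yl)cyclohex-4-en-1-ol | C=C(C)[C@H]1CC=C(C)C[C@]1(O)C#C
F4 | step 9 | (1R,2R)-1-{(E)-2-[benzyl(dimethyl)silyl]ethenyl}-5-methyl-2-(prop-1-en-2-yl)cyclohex-4-en-1-ol | C=C(C)[C@H]1CC=C(C)C[C@]1(O)/C=C/[Si](C)(C)Cc1ccccc1
F5 | step 9 | methyl 2-[(1R,2R,4E,7Z)-2-[benzyl(dimethyl)silyl]-4,8-dimethyl-10-oxocyclodeca-4,7-dien-1-yl]prop-2-enoate | COC(=O)C(=C)[C@@H]1C(=O)C/C(C)=C\C/C=C(C)/C[C@H]1[Si](C)(C)Cc1ccccc1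
F6 | step 11 | (6R,7R,8S)-8-hydroxygermacra-1(10)Z,3E,11(13)-trien-12,6-olide | C=C1C(=O)O[C@@H]2C/C(C)=C/C/C=C(C)\C[C@H](O)[C@@H]12
F7 | step 11 | (6R,7R,8R)-8-formyloxygermacra-1(10)Z,3E,11(13)-trien-12,6-olide | C=C1C(=O)O[C@@H]2C/C(C)=C/C/C=C(C)\C[C@@H](OC=O)[C@@H]12
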